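(All constants were drawn at random within sensible limits; the flask was simulated.)

At late times the reagent has gone one of two ways, into target or into self-condensation product, and the split between them is the question of this flask.

    reagent + free catalyst ⇌ catalyst intermediate A (K1 = 2.5 L mol⁻¹, k1 = 63 L mol⁻¹ s⁻¹)
    catalyst intermediate A ⇌ catalyst intermediate B (K2 = 1.4, k2 = 31 s⁻¹)
    substrate + catalyst intermediate B ⇌ catalyst intermediate C (K3 = 0.26 L mol⁻¹, k3 = 47 L mol⁻¹ s⁻¹)
    catalyst intermediate C ⇌ catalyst intermediate D (K4 = 0.69, k4 = 43 s⁻¹)
    catalyst intermediate D → free catalyst + target (k5 = 83 s⁻¹)
    2 reagent → self-condensation product (k6 = 0.054 L mol⁻¹ s⁻¹)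

substrate 0.68 M; reagent 0.800 equiv; free catalyst 0.5 mol%

- the form that holds most of the catalyst when 30 % of the substrate are converted (catalyst intermediate C / free catalyst / catalyst intermediate D / catalyst intermediate A / catalyst intermediate B)
- its share of the catalyst then
- factor on the rate of making target when 30 % of the substrate are converted if free catalyst is charged twice over
- factor on the rate when 30 % of the substrate are converted if free catalyst is charged at 5 mol% instead

By hand, start from the tail. Thin reagent meets nearly free catalyst, and the intermediates hold a steady state, so the reagent is lost by a pseudo-first-order capture. Back-steps return part of what step 1 takes. Chaining the forward and back rates, with 70.0 % of the substrate left, divides step 1 by 8.54. The capture constant is therefore 0.0251 s⁻¹, a half-life of 27.6 s. Self-condensation has a first half-life of 17.0 s at the full charge, and its rate falls with the square of the reagent. The two routes take reagent equally fast at 42.7 % of the reagent charge, the crossover fraction. Above it, self-condensation takes more; below it, the catalyst does. Dividing capture by total loss and integrating over the reagent gives the target as a fraction of the reagent charge: the crossover fraction times the natural logarithm of one plus its inverse. On the substrate this is an estimated yield of 41.2 %. That counts the catalyst as free throughout, yet K1 times the charged reagent is 1.36, greater than one, so early on step 1 ties up catalyst and the estimate should run high; it gives no share of the catalyst.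

Now turn the settings. Twice the catalyst moves the crossover to 85.4 % and the estimated yield to 53.0 %. A charge of 5 mol% moves them to 427 % and 71.9 %. Twice the reagent lowers the crossover to 21.4 % of its larger charge, and the estimated yield becomes 59.4 %.

The forecast differs, placing the ceiling near 31 % and leaving “the catalyst sitting free and waiting for reagent”. It names free catalyst as the resting state at 96 % (range 88 % to 99.3 %), with rate factors of 20 (9 to 50) for twice the catalyst and 180 (80 to 500) for 5 mol%.

The simulation gives free catalyst as the resting state at 96.3 %, with rate factors of 16.6 for twice the catalyst, 152 for 5 mol%, and 5.25 for twice the reagent. At 25.0 s the reagent of the 0.5 mol% flask stands at 32.2 %, below the reckoned crossover of 42.7 %, with self-condensation product already at 0.139 M of the 0.166 M present at 250 s, when target stands at 31.0 %, less than the estimated 41.2 %. The flask at 5 mol% has its reckoned crossover at 427 %, above its reagent charge, and its rate at 30 % conversion is 152 times that of the 0.5 mol% flask.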